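Weigh, before charging the flask, whether a little more Rgt or a little more Kat buys more rate of making Tgt at the conversion asked about.

all flasks: Oth 40 µM
- north: Sbt 0.010 M; Sbt2 0.010 M; Rgt 0.022 M; Kat 86 µM; run made earlier
- east: Sbt 0.015 M; Sbt2 0.015 M; Rgt 0.022 M; Kat 86 µM; run made earlier
- west: Sbt 0.020 M; Sbt2 0.020 M; Rgt 0.022 M; Kat 130 µM; run made earlier
- flask: Sbt 0.020 M; Sbt2 0.020 M; Rgt 0.0220 M; Kat 86 µM

| run | time / min | Tgt / % | Sbt / % |
|---|---|---|---|
| north | 12.0 | 7.6 | 42.8 |
| north | 25.0 | 10.8 | 39.3 |
| north | 30.0 | 12.3 | 37.5 |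
| north | 50.0 | 17.3 | 31.7 |
| north | 60.0 | 19.6 | 29.7 |
| north | 80.0 | 23.7 | 26.0 |
| east | 6.00 | 5.2 | 45.6 |
| east | 10.0 | 5.9 | 43.5 |
| east | 15.0 | 7.7 | 43.4 |
| east | 25.0 | 11.2 | 38.3 |
| east | 30.0 | 11.8 | 37.6 |
| east | 50.0 | 17.3 | 33.1 |
| east | 80.0 | 22.7 | 28.6 |
| west | 15.0 | 10.5 | 39.6 |
| west | 30.0 | 15.8 | 33.9 |
| west | 50.0 | 20.3 | 30.1 |
| west | 60.0 | 22.1 | 28.8 |
| west | 80.0 | 24.6 | 25.2 |

(each reading ± 0.5 percentage points)

- Kat is single-handed; Sbt and Sbt2 are mirror images of each other, charged as a racemate, each of them at the stated concentration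
- no earlier run changes the charge of Rgt; that part of a forecast is a guess

1. apparent order in Kat when 30 % of the Sbt and Sbt2 together are converted (percent change of the rate of making Tgt for one percent more Kat charged)
2. apparent order in Rgt when 30 % of the Sbt and Sbt2 together are converted (percent change of the rate of making Tgt for one percent more Rgt charged)

After 30.0 min, west with 130 µM of Kat and 0.020 M of Sbt holds 15.8 % Tgt against 11.8 % in east with 86 µM of Kat and 0.015 M of Sbt, but at 80.0 min west holds 24.6 % against 22.7 %, so west's early lead shrinks, though two settings differ between these runs. No run varies Rgt, so this reckoning for the flask is a guess: the rate goes with the first power of Rgt, and each substrate molecule takes one Rgt.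

Against Sbt and Sbt2 together, Rgt is the limiting reagent, charged at 0.550 equivalents. At 30 % conversion the flask has used 0.0120 M of Rgt, however long that takes, which leaves 0.0100 M. Extra charge adds to that remainder undiminished, so time drops out of the comparison. The lever is 2.20, the charge divided by what is left of it at the moment looked at, and it is the percent gain in the remainder for one percent more charged. This reckoning therefore commits to an order in Rgt of 2.20, and the extra goes into Rgt unless Kat's order proves higher.

The forecast differs, with 1 for Rgt and 0.8 for Kat: “I take about 1, with wide uncertainty”.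

The flask gives 2.2 for Rgt and 1.3 for Kat.

    Rgt + Kat + Sbt → Kat + Tgt (k = 270 /M²/s)
    Rgt + Kat + Sbt2 → Kat + Tgt2 (k = 130 /M²/s)
    Kat + Oth → Zed (k = 190 /M/s)
    2 Kat ⇌ Oth2 (K = 14000 /M, k = 17.0 /M/s)

The division that gave 2.20 for Rgt can also be done on Kat. Oth, down to 0 % after 40.0 min, has locked away its 40 µM of Kat as Zed, so the 86 µM charged, divided by the Kat that Oth leaves, gives 1.87, and this flask run without the pairing of Kat into Oth2 has order 1.9. With the pairing restored, 22.8 % of the catalyst stands as Oth2 at 73.6 min, and the order comes down to 1.3.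

All runs were computed on assumed constants; noise was put on by code.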